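**Plan**

- Retrosynthesis: the 3'-O-benzyl bond and the O-methyl bonds at O5 and O6 are cut first as protecting groups, then O1–C2 of the pyranone, and last C8a–O1 together with C4a–C4. This leaves 3,4,5,6-tetramethoxybenzyne and 3-(3-benzyloxy-4-methoxyphenyl)propiolic acid.
- Enabling feature: in ring A, C8a carries O1 and the neighbouring C4a carries the acyl carbon C4, the pair of ortho bonds an aryne can take up in one event. With C5–C8 all oxygenated, the aryne has a mirror plane through its triple bond, so only one insertion product exists.
- Forward order: ring A is carried intact from 1,2,3,4-tetramethoxybenzene to an ortho-silylaryl triflate, and ring B arrives as the propiolic acid made from O-benzylisovanillin. The aryne insertion joins ring A to the C4–C3–C2 chain, ring C is then closed in the 6-endo mode, and the 5-O-methyl, 6-O-methyl and benzyl groups are removed last.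
- Stereochemistry: the target has no stereocentre and no stereogenic double bond, so nothing has to be set.

Key step: step 7

Remark: 1,2,3,4-tetramethoxybenzene and 3-(benzyloxy)-4-methoxybenzaldehyde (O-benzylisovanillin) are taken as purchasable; the latter is otherwise one O-benzylation away from isovanillin.

**Route**

Step 1
Reactants: 1 1,2,3,4-tetramethoxybenzene
Product: 4 2,3,4,5-tetramethoxyphenol, via aryllithium 2 (not isolated), via arylboronate 3 (not isolated)
Conditions: n-BuLi, TMEDA, THF, 0 °C; B(OMe)3, −78 °C → rt; AcOH, 30% H2O2, 0 °C → rt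
Reagents that add atoms: hydrogen peroxide, OO
Why: Directed ortho-lithiation beside a methoxy group (the two ring hydrogens are equivalent), trapping on boron and peroxide oxidation of the C–B bond is the standard lithiation–borylation–oxidation way to turn a polymethoxyarene into its phenol.

Step 2
Reactants: 4 2,3,4,5-tetramethoxyphenol
Product: 5 2-bromo-3,4,5,6-tetramethoxyphenol
Conditions: NBS, CH2Cl2, −20 → 0 °C
Reagents that add atoms: N-bromosuccinimide, O=C1CCC(=O)N1Br
Why: Electrophilic aromatic bromination can only go to the single unsubstituted ring carbon, which is ortho to the hydroxyl group, and anhydrous NBS at low temperature should keep oxidation of the electron-rich phenol in check.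

Step 3
Reactants: 5 2-bromo-3,4,5,6-tetramethoxyphenol
Product: 6 (2-bromo-3,4,5,6-tetramethoxyphenoxy)trimethylsilane
Conditions: HMDS, THF, 70 °C; evaporate
Reagents that add atoms: hexamethyldisilazane, C[Si](C)(C)N[Si](C)(C)C
Why: O-Silylation of a phenol with HMDS needs no added base and gives only ammonia beside the silyl ether, so the crude product can be carried on after evaporation.

Step 4
Reactants: 6 (2-bromo-3,4,5,6-tetramethoxyphenoxy)trimethylsilane
Product: 9 2,3,4,5-tetramethoxy-6-(trimethylsilyl)phenyl trifluoromethanesulfonate, via silyloxy aryllithium 7 (not isolated), via lithium silylphenolate 8 (not isolated)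
Conditions: n-BuLi, THF, −100 → −78 °C; Tf2O, −100 → −78 °C
Reagents that add atoms: trifluoromethanesulfonic anhydride, O=S(=O)(OS(=O)(=O)C(F)(F)F)C(F)(F)F
Why: Bromine–lithium exchange gives an aryllithium that takes the silyl group from the neighbouring oxygen (retro-Brook 1,3-shift from O to C, driven by formation of the phenolate), and O-triflation of that phenolate is the established route to ortho-silylaryl triflates, including ones flanked by methoxy groups.

Step 5
Reactants: 10 3-(benzyloxy)-4-methoxybenzaldehyde
Product: 11 2-(benzyloxy)-4-(2,2-dibromoethenyl)-1-methoxybenzene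
Conditions: CBr4, PPh3, Zn, CH2Cl2, 0 °C → rt
Reagents that add atoms: carbon tetrabromide, BrC(Br)(Br)Br
Why: First stage of the Corey–Fuchs sequence, in which the dibromomethylene ylide made from CBr4, PPh3 and Zn undergoes a Wittig reaction with the aromatic aldehyde.

Step 6
Reactants: 11 2-(benzyloxy)-4-(2,2-dibromoethenyl)-1-methoxybenzene
Product: 13 3-(3-benzyloxy-4-methoxyphenyl)propiolic acid, via lithium acetylide 12 (not isolated)
Conditions: n-BuLi (2.2 equiv), THF, −78 °C; CO2, −78 °C → rt; 1 M HCl
Reagents that add atoms: carbon dioxide, O=C=O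
Why: Second stage of the Corey–Fuchs sequence, in which elimination and bromine–lithium exchange by two equivalents of n-BuLi give the lithium acetylide, which is carboxylated by CO2 at a temperature where the benzyl ether is not metalated.

Step 7
Reactants: 9 2,3,4,5-tetramethoxy-6-(trimethylsilyl)phenyl trifluoromethanesulfonate; 13 3-(3-benzyloxy-4-methoxyphenyl)propiolic acid
Product: 15 3-(3-benzyloxy-4-methoxyphenyl)-1-(2-hydroxy-3,4,5,6-tetramethoxyphenyl)prop-2-yn-1-one, via tetramethoxybenzyne 14 (not isolated)
Conditions: 13 (1.3 equiv), CsF (4 equiv), THF, sealed tube, 125 °C, stopped when 9 is consumed; 1 M HCl work-up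
Reagents that add atoms: none
Why: Fluoride strips the silyl group of 9 and triflate leaves, giving the aryne 14; the caesium carboxylate of 13 adds to it through oxygen (C8a–O1), and the ortho aryl anion so formed attacks the carbonyl of the aryl ester it has just made, the four-membered alkoxide then breaking its C–O bond so that the acyl group ends on carbon (C4a–C4) beside a phenoxide. The closest known reaction type is the fluoride-induced insertion of arynes into the acyl C–O bond of carboxylic acids, an anionic Fries-type acyl shift that delivers ortho-hydroxyaryl ketones and has been run with arylpropiolic acids. No ring of the product is closed here (the four-membered ring is only a transient) and no stereocentre is formed. Regiochemistry, the usual weakness of aryne additions, does not arise because 14 has a mirror plane through the triple bond and both termini are flanked by methoxy groups, so either sense of addition gives 15. The selectivity that is needed is acyl transfer ahead of proton capture by the aryl anion (which would leave the aryl propiolate) and ahead of attack on the alkyne terminus (which would lead to a 4-arylcoumarin): the ester carbonyl lies next to the carbanion while the Z-ester geometry turns the alkyne away from it, and sparingly soluble CsF in hot THF keeps aryne and proton donors at low concentration. The hydrogen bond of the new phenol to the ketone and the electron-rich aryl group on the alkyne should slow conjugate closure, and any part of 15 that does close in the pot is already flavone 17, the product of step 8.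

Step 8
Reactants: 15 3-(3-benzyloxy-4-methoxyphenyl)-1-(2-hydroxy-3,4,5,6-tetramethoxyphenyl)prop-2-yn-1-one
Product: 17 2-(3-benzyloxy-4-methoxyphenyl)-5,6,7,8-tetramethoxy-4H-chromen-4-one, via diethylamino enone 16 (not isolated)
Conditions: Et2NH, EtOH, reflux
Reagents that add atoms: none
Why: Aza-Michael addition of Et2NH to the ynone gives the β-amino enone 16, and intramolecular addition–elimination by the phenol at that same carbon (amine-mediated 6-endo closure of an ortho-hydroxyaryl ynone) can only form the pyranone, so the aurone of a 5-exo closure is excluded.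

Step 9
Reactants: 17 2-(3-benzyloxy-4-methoxyphenyl)-5,6,7,8-tetramethoxy-4H-chromen-4-one
Product: 18 2-(3-benzyloxy-4-methoxyphenyl)-5,6-dihydroxy-7,8-dimethoxy-4H-chromen-4-one
Conditions: AlBr3, MeCN, 0 °C → rt; 2 M HCl, 60 °C
Reagents that add atoms: none
Why: Chelation-directed Lewis-acid ether cleavage, in which aluminium held between the C4 carbonyl and O5 removes the peri 5-methyl group first and the 5-O-aluminium species then reaches the adjacent 6-methoxy oxygen so that bromide takes that methyl too, whereas the 7-, 8- and 4'-methyl ethers have no such anchored neighbour; benzyl ether lost at this stage would only deliver the target one step early.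

Step 10
Reactants: 18 2-(3-benzyloxy-4-methoxyphenyl)-5,6-dihydroxy-7,8-dimethoxy-4H-chromen-4-one
Product: 19 5,6-dihydroxy-2-(3-hydroxy-4-methoxyphenyl)-7,8-dimethoxy-4H-chromen-4-one (5,6,3'-trihydroxy-7,8,4'-trimethoxyflavone)
Conditions: H2 (1 atm), 10% Pd/C, EtOAc–MeOH, rt
Reagents that add atoms: none
Why: Heterogeneous catalytic hydrogenolysis of the benzyl aryl ether is selective over the vinylogous-ester C2–C3 double bond and leaves the methyl ethers and the 5,6-diol untouched.

**Compound list**

1 | 1,2,3,4-tetramethoxybenzene | COc1ccc(OC)c(OC)c1OC | starting material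
2 | (2,3,4,5-tetramethoxyphenyl)lithium | [Li]c1cc(OC)c(OC)c(OC)c1OC | intermediate
3 | dimethyl (2,3,4,5-tetramethoxyphenyl)boronate | COB(OC)c1cc(OC)c(OC)c(OC)c1OC | intermediate
4 | 2,3,4,5-tetramethoxyphenol | COc1cc(O)c(OC)c(OC)c1OC | intermediate
5 | 2-bromo-3,4,5,6-tetramethoxyphenol | COc1c(Br)c(O)c(OC)c(OC)c1OC | intermediate
6 | (2-bromo-3,4,5,6-tetramethoxyphenoxy)trimethylsilane | COc1c(Br)c(O[Si](C)(C)C)c(OC)c(OC)c1OC | intermediate
7 | [2,3,4,5-tetramethoxy-6-(trimethylsilyloxy)phenyl]lithium | [Li]c1c(OC)c(OC)c(OC)c(OC)c1O[Si](C)(C)C | intermediate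
8 | lithium 2,3,4,5-tetramethoxy-6-(trimethylsilyl)phenolate | [Li+].[O-]c1c(OC)c(OC)c(OC)c(OC)c1[Si](C)(C)C | intermediate
9 | 2,3,4,5-tetramethoxy-6-(trimethylsilyl)phenyl trifluoromethanesulfonate | COc1c(OC)c(OC)c([Si](C)(C)C)c(OS(=O)(=O)C(F)(F)F)c1OC | intermediate
10 | 3-(benzyloxy)-4-methoxybenzaldehyde | COc1ccc(C=O)cc1OCc1ccccc1 | starting material
11 | 2-(benzyloxy)-4-(2,2-dibromoethenyl)-1-methoxybenzene | COc1ccc(C=C(Br)Br)cc1OCc1ccccc1 | intermediate
12 | lithium (3-benzyloxy-4-methoxyphenyl)acetylide | [Li]C#Cc1ccc(OC)c(OCc2ccccc2)c1 | intermediate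
13 | 3-(3-benzyloxy-4-methoxyphenyl)propiolic acid | OC(=O)C#Cc1ccc(OC)c(OCc2ccccc2)c1 | intermediate
14 | 3,4,5,6-tetramethoxybenzyne | COC1=C(OC)C(OC)=C(OC)C#C1 | intermediate
15 | 3-(3-benzyloxy-4-methoxyphenyl)-1-(2-hydroxy-3,4,5,6-tetramethoxyphenyl)prop-2-yn-1-one | COc1ccc(C#CC(=O)c2c(O)c(OC)c(OC)c(OC)c2OC)cc1OCc1ccccc1 | intermediate
16 | (E)-3-(3-benzyloxy-4-methoxyphenyl)-3-(diethylamino)-1-(2-hydroxy-3,4,5,6-tetramethoxyphenyl)prop-2-en-1-one | CCN(CC)/C(=C/C(=O)c1c(O)c(OC)c(OC)c(OC)c1OC)c1ccc(OC)c(OCc2ccccc2)c1 | intermediate
17 | 2-(3-benzyloxy-4-methoxyphenyl)-5,6,7,8-tetramethoxy-4H-chromen-4-one | COc1ccc(-c2cc(=O)c3c(OC)c(OC)c(OC)c(OC)c3o2)cc1OCc1ccccc1 | intermediate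
18 | 2-(3-benzyloxy-4-methoxyphenyl)-5,6-dihydroxy-7,8-dimethoxy-4H-chromen-4-one | COc1ccc(-c2cc(=O)c3c(O)c(O)c(OC)c(OC)c3o2)cc1OCc1ccccc1 | intermediate
19 | 5,6-dihydroxy-2-(3-hydroxy-4-methoxyphenyl)-7,8-dimethoxy-4H-chromen-4-one | COc1ccc(-c2cc(=O)c3c(O)c(O)c(OC)c(OC)c3o2)cc1O | target

**Step count**

Total: 10 steps. Longest linear sequence: 8 steps (steps 1–4 and 7–10, from 1 to 19); the ring B branch (steps 5 and 6) joins at step 7.

**Steps most likely to fail**

1. Step 7. What may go wrong: the aryl anion picks up a proton before the acyl group moves, so that only O-arylation of the acid results; the propiolate loses CO2 at 125 °C; or the phenoxide closes in the 5-exo mode in the hot fluoride medium. The fallback gives up the aryne and builds the flavone by the chalcone route; it sets out from phenol 4 and aldehyde 10. C-Acetylation of 4 at its only free ring position with AcOH and BF3·OEt2 at 90 °C (Friedel–Crafts acylation ortho to the hydroxyl group) should give 1-(2-hydroxy-3,4,5,6-tetramethoxyphenyl)ethan-1-one F1. Claisen–Schmidt condensation of this ketone with 10 (KOH, EtOH, rt) should give (E)-3-(3-benzyloxy-4-methoxyphenyl)-1-(2-hydroxy-3,4,5,6-tetramethoxyphenyl)prop-2-en-1-one F2. Heating the chalcone with catalytic I2 in DMSO at 130 °C (oxidative cyclisation of a 2'-hydroxychalcone) should give flavone 17, where the route is rejoined before step 9.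

2. Step 9. What may go wrong: the Lewis acid fails to discriminate, stopping after the 5-methyl ether or going on to the 7-methyl ether, or it strips the benzyl group and then the neighbouring 4'-methyl ether from the aluminium 3'-phenoxide. The fallback removes the 6-methyl group oxidatively instead of by a second Lewis-acid cleavage; it sets out from 17. AlCl3 in MeCN, which is limited to the carbonyl-chelated position and mild enough that the benzyl ether is expected to stay, should give 2-(3-benzyloxy-4-methoxyphenyl)-5-hydroxy-6,7,8-trimethoxy-4H-chromen-4-one F3. IBX in DMF at rt delivers oxygen only to the carbon ortho to the free phenol, which here is C6, and should give with loss of methanol the ortho-quinone 2-(3-benzyloxy-4-methoxyphenyl)-7,8-dimethoxy-4H-chromene-4,5,6-trione F4. Reduction of this quinone with aqueous Na2S2O4 in the work-up should give 18, where the route is rejoined before step 10.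

3. Step 4. What may go wrong: the aryllithium is protonated before silicon migrates, the migration stays incomplete in the crowded ring, or the hindered phenolate resists triflation. The fallback puts silicon on carbon by directed ortho-metalation of a carbamate and replaces steps 2 to 4; it sets out from 4. Isopropyl isocyanate with catalytic Et3N in CH2Cl2 should give 2,3,4,5-tetramethoxyphenyl N-isopropylcarbamate F5. Transient N-silylation (TBSOTf, TMEDA, Et2O), ortho-lithiation with n-BuLi at −78 °C and a TMSCl quench should give 2,3,4,5-tetramethoxy-6-(trimethylsilyl)phenyl N-isopropylcarbamate F6. DBU and Et2NH in MeCN at 40 °C should release 2,3,4,5-tetramethoxy-6-(trimethylsilyl)phenol F7, and PhNTf2 added to the same pot should give triflate 9, where the route is rejoined before step 7.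

**Further compounds**

F1 | step 7 | 1-(2-hydroxy-3,4,5,6-tetramethoxyphenyl)ethan-1-one | CC(=O)c1c(O)c(OC)c(OC)c(OC)c1OC
F2 | step 7 | (E)-3-(3-benzyloxy-4-methoxyphenyl)-1-(2-hydroxy-3,4,5,6-tetramethoxyphenyl)prop-2-en-1-one | COc1ccc(/C=C/C(=O)c2c(O)c(OC)c(OC)c(OC)c2OC)cc1OCc1ccccc1
F3 | step 9 | 2-(3-benzyloxy-4-methoxyphenyl)-5-hydroxy-6,7,8-trimethoxy-4H-chromen-4-one | COc1ccc(-c2cc(=O)c3c(O)c(OC)c(OC)c(OC)c3o2)cc1OCc1ccccc1
F4 | step 9 | 2-(3-benzyloxy-4-methoxyphenyl)-7,8-dimethoxy-4H-chromene-4,5,6-trione | O=C1C=C(c2ccc(OC)c(OCc3ccccc3)c2)OC2=C1C(=O)C(=O)C(OC)=C2OC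
F5 | step 4 | 2,3,4,5-tetramethoxyphenyl N-isopropylcarbamate | CC(C)NC(=O)Oc1cc(OC)c(OC)c(OC)c1OC
F6 | step 4 | 2,3,4,5-tetramethoxy-6-(trimethylsilyl)phenyl N-isopropylcarbamate | CC(C)NC(=O)Oc1c([Si](C)(C)C)c(OC)c(OC)c(OC)c1OC
F7 | step 4 | 2,3,4,5-tetramethoxy-6-(trimethylsilyl)phenol | COc1c(O)c([Si](C)(C)C)c(OC)c(OC)c1OC
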